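**Retrosynthetic overview**

- The target comes from a hexa-O-benzyl tetralone by one global hydrogenolysis.
- The strategy rests on ring B: its C1 ketone carbon and its C4 methine (the carbon carrying the aroyl group) are bonded to the adjacent carbons C8a and C4a of resorcinol ring A, with C1 next to the C8 oxygen. This is the ortho acyl/alkyl pattern an aryne leaves after inserting into a C(alpha)–C(acyl) bond.
- Ring B is therefore made by insertion of 3,5-bis(benzyloxy)benzyne into the ring C(=O)–CH(aroyl) bond of a 2-aroyl-3-(benzyloxy)-3-methylcyclobutanone, which enlarges the four-membered ring to the six-membered one.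
- The cyclobutanone comes from a dichloroketene [2+2] with 2-(benzyloxy)propene and dechlorination; C3 is fixed by chiral lithium amide deprotonation, and aldol addition to the ring C aldehyde plus oxidation installs the aroyl group.
- Ring order: rings A and C are bought as benzenoids; the pyrone is closed first (dioxinone thermolysis), then the cyclobutane, and ring B last.

Key step: step 13

Remark 1: ring positions follow 3,4-dihydronaphthalen-1(2H)-one numbering for rings A and B (C1 ketone, C3 carbinol, C4 methine, C4a/C8a fusion); ring C is the benzoyl ring.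
Remark 2: 3,5-bis(benzyloxy)phenol and 2-(benzyloxy)propene are taken as purchasable; starting from phloroglucinol or benzyl acetate would add one or two routine steps each.
Remark 3: which enantiomer of the lithium amide removes the α-proton leading to the (3R) series cannot be predicted with confidence for a 3-alkoxy-3-methylcyclobutanone; the (R,R)-base is written, and its antipode is used if a pilot correlation shows the opposite sense.

**Route**

Step 1
Reactants: 1 3,5-bis(benzyloxy)phenol
Product: 2 3,5-bis(benzyloxy)-2-bromophenol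
Conditions: NBS (1.0 equiv), CH2Cl2, −78 to 0 °C
Reagents that add atoms: N-bromosuccinimide, O=C1CCC(=O)N1Br
Why: Electrophilic aromatic bromination; the two equivalent positions between OH and OBn (ortho to the free hydroxyl, para to the far ether) are less hindered than the position between the two benzyloxy groups, so monobromination should fall there.

Step 2
Reactants: 2 3,5-bis(benzyloxy)-2-bromophenol
Product: 5 3,5-bis(benzyloxy)-2-(trimethylsilyl)phenyl trifluoromethanesulfonate, via aryl trimethylsilyl ether 3 (not isolated), via lithium 2-silylphenoxide 4 (not isolated)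
Conditions: HN(SiMe3)2, THF, 65 °C, evaporate; n-BuLi, THF, −78 °C; Tf2O, −78 °C to rt
Reagents that add atoms: hexamethyldisilazane, C[Si](C)(C)N[Si](C)(C)C; trifluoromethanesulfonic anhydride, O=S(=O)(OS(=O)(=O)C(F)(F)F)C(F)(F)F
Why: O-silylation, bromine–lithium exchange, 1,3-O-to-C silyl shift (retro-Brook rearrangement) and triflation of the phenoxide is the standard one-flask route to ortho-silylaryl triflates, and the halogen–metal exchange is far faster than any deprotonation of the benzyl ethers.

Step 3
Reactants: 6 methyl (3,5-dihydroxyphenyl)acetate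
Product: 7 methyl [3,5-bis(benzyloxy)phenyl]acetate
Conditions: BnBr, K2CO3, acetone, 56 °C
Reagents that add atoms: benzyl bromide, BrCc1ccccc1
Why: Williamson ether synthesis on both phenols; carbonate is too weak to enolise the ester.

Step 4
Reactants: 7 methyl [3,5-bis(benzyloxy)phenyl]acetate
Product: 8 [3,5-bis(benzyloxy)phenyl]acetic acid
Conditions: LiOH, THF–MeOH–H2O, rt; then 1 M HCl
Reagents that add atoms: lithium hydroxide, [Li+].[OH-]
Why: Saponification of an unhindered methyl ester.

Step 5
Reactants: 8 [3,5-bis(benzyloxy)phenyl]acetic acid, 9 2,2,6-trimethyl-4H-1,3-dioxin-4-one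
Product: 12 6-{3-[3,5-bis(benzyloxy)phenyl]-2-oxopropyl}-2,2-dimethyl-4H-1,3-dioxin-4-one, via arylacetyl chloride 10 (not isolated), via lithium dienolate 11 (not isolated)
Conditions: 8, (COCl)2, cat. DMF, CH2Cl2, 0 °C to rt, evaporate; 9, LiN(SiMe3)2 (2.2 equiv), THF, −78 °C; add 10, −78 °C; aq NH4Cl
Reagents that add atoms: none
Why: Acid chloride formation and γ-selective C-acylation of the dioxinone dienolate (vinylogous Claisen condensation); the second equivalent of dienolate takes up the acidic proton of the β-keto product, and any arylketene formed from 10 acylates the dienolate to the same product.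

Step 6
Reactants: 12 6-{3-[3,5-bis(benzyloxy)phenyl]-2-oxopropyl}-2,2-dimethyl-4H-1,3-dioxin-4-one
Product: 14 6-[3,5-bis(benzyloxy)benzyl]-4-hydroxy-2H-pyran-2-one, via acylketene 13 (not isolated)
Conditions: PhMe, 110 °C
Reagents that add atoms: none
Why: Retro-hetero-Diels–Alder loss of acetone gives an acylketene that is captured by the enol oxygen of the remote ketone, the established dioxinone route to 6-substituted 4-hydroxy-2-pyrones.

Step 7
Reactants: 14 6-[3,5-bis(benzyloxy)benzyl]-4-hydroxy-2H-pyran-2-one
Product: 15 4-(benzyloxy)-6-[3,5-bis(benzyloxy)benzyl]-2H-pyran-2-one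
Conditions: BnOH, PPh3, DIAD, THF, 0 °C to rt
Reagents that add atoms: benzyl alcohol, OCc1ccccc1
Why: Mitsunobu alkylation of the acidic 4-hydroxyl goes on oxygen and avoids the C3-benzylation that benzyl halide and base can give.

Step 8
Reactants: 15 4-(benzyloxy)-6-[3,5-bis(benzyloxy)benzyl]-2H-pyran-2-one
Product: 17 2,4-bis(benzyloxy)-6-{[4-(benzyloxy)-2-oxo-2H-pyran-6-yl]methyl}benzaldehyde, via iminium salt 16 (not isolated)
Conditions: POCl3, DMF, 0 to 50 °C; then aq NaOAc, rt
Reagents that add atoms: N,N-dimethylformamide, CN(C)C=O; water, O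
Why: Vilsmeier–Haack formylation should take the ring C position ortho to the CH2 group (ortho to one ether, para to the other), as 3,5-dialkoxytoluenes do, while the electron-poor 4-alkoxypyrone is far less nucleophilic.

Step 9
Reactants: 18 2-(benzyloxy)propene, 19 trichloroacetyl chloride
Product: 21 rac-3-(benzyloxy)-2,2-dichloro-3-methylcyclobutan-1-one, via dichloroketene 20 (not isolated)
Conditions: Zn–Cu couple, Et2O–DME, rt, slow addition of 19
Reagents that add atoms: none
Why: Ketene–alkene [2+2] cycloaddition; the nucleophilic CH2 terminus of the enol ether bonds to the ketene carbonyl carbon, which places the oxygenated carbon at C3, and the racemic C3 centre becomes a non-stereogenic carbon again in step 10.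

Step 10
Reactants: 21 rac-3-(benzyloxy)-2,2-dichloro-3-methylcyclobutan-1-one
Product: 22 3-(benzyloxy)-3-methylcyclobutan-1-one
Conditions: Zn dust, AcOH, rt
Reagents that add atoms: none
Why: Reductive dechlorination of an α,α-dichloroketone, as used for 3-(benzyloxy)cyclobutanone itself; protonation of the zinc enolate outruns β-elimination of the benzyloxy group, and the product is achiral with two enantiotopic CH2 groups.

Step 11
Reactants: 22 3-(benzyloxy)-3-methylcyclobutan-1-one, 17 2,4-bis(benzyloxy)-6-{[4-(benzyloxy)-2-oxo-2H-pyran-6-yl]methyl}benzaldehyde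
Product: 24 (3R)-3-(benzyloxy)-2-{[2,4-bis(benzyloxy)-6-{[4-(benzyloxy)-2-oxo-2H-pyran-6-yl]methyl}phenyl](hydroxy)methyl}-3-methylcyclobutan-1-one as a mixture of epimers at C2 and the carbinol carbon, via lithium enolate 23 (not isolated)
Conditions: (R,R)-[PhCH(Me)]2NH, n-BuLi, LiCl, THF, −100 °C; add 22; then 17 (0.9 equiv), −100 to −78 °C; aq NH4Cl at −78 °C
Reagents that add atoms: none
Why: Enantioselective deprotonation of a prochiral cyclobutanone by a C2-symmetric chiral lithium amide, then aldol addition; the base selects one of the two enantiotopic CH2 groups and so fixes C3 as (R), while the two new centres (C2 and the carbinol carbon) need no control because step 12 removes one and makes the other epimerisable.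

Step 12
Reactants: 24 (3R)-aldol adduct
Product: 25 (2R,3R)-3-(benzyloxy)-2-[2,4-bis(benzyloxy)-6-{[4-(benzyloxy)-2-oxo-2H-pyran-6-yl]methyl}benzoyl]-3-methylcyclobutan-1-one
Conditions: Dess–Martin periodinane, NaHCO3, CH2Cl2, 0 °C; cold neutral work-up, crude used at once
Reagents that add atoms: none
Why: Dess–Martin oxidation of a β-hydroxy ketone to the 1,3-diketone under buffered conditions; C2 is now a freely epimerisable 1,3-dicarbonyl carbon that should settle with the aroyl group trans to methyl (or enolise), only C3 holding fixed configuration, and the push–pull cyclobutane is not chromatographed.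

Step 13
Reactants: 25 (2R,3R)-2-aroyl-3-(benzyloxy)-3-methylcyclobutan-1-one, 5 3,5-bis(benzyloxy)-2-(trimethylsilyl)phenyl trifluoromethanesulfonate
Product: 28 (3R,4S)-3,6,8-tris(benzyloxy)-4-[2,4-bis(benzyloxy)-6-{[4-(benzyloxy)-2-oxo-2H-pyran-6-yl]methyl}benzoyl]-3-methyl-3,4-dihydronaphthalen-1(2H)-one, via aryne 26 (not isolated), via benzocyclobutenoxide 27 (not isolated)
Conditions: 5 (1.5 equiv), KF, 18-crown-6, THF, 0 °C to rt; pH 7 phosphate buffer
Reagents that add atoms: none
Why: Fluoride cleaves the C–Si bond of 5 and expels triflate to give aryne 26 while the basic medium holds 25 as its 1,3-diketonate, whose central carbon adds to the aryne carbon remote from the flanking benzyloxy group (the future C4a) and so leaves the aryl anion on C8a, next to oxygen, where it is inductively stabilised. This anion closes 4-exo-trig onto the cyclobutanone carbonyl to give benzocyclobutenoxide 27, and retro-aldol-type scission of the bond shared by the two four-membered rings (C1–C4) releases the strain of both and leaves the six-membered ketone with an aroyl-stabilised benzylic carbanion at C4, which is protonated. The closest known reaction type is the aryne acyl-alkylation (C–C sigma-bond insertion) of β-keto esters and 1,3-diketones, including the two-carbon ring expansion of cyclic β-keto esters. Ring B is thus formed by enlargement from four to six atoms and not by a direct cyclisation, with C4–C4a made by intermolecular enolate arylation and C1–C8a by the 4-exo-trig closure. C3 is carried through untouched, and the new centre C4 is set by protonation and equilibration of the acidic C4–H under control of C3, the aroyl group settling trans to methyl and gauche to the smaller oxygen substituent. The step needs regioselective aryne capture, which the 3-benzyloxy group of the aryne secures, and attack of the aryl anion on the ring ketone and not on the aroyl carbonyl, which the strain-activated unhindered cyclobutanone carbonyl should win against a di-ortho-substituted aryl ketone; room temperature and a neutral quench limit β-elimination of benzyl alcohol from C3.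

Step 14
Reactants: 28 hexa-O-benzyl tetralone
Product: 29 (3R,4S)-4-{2,4-dihydroxy-6-[(4-hydroxy-2-oxo-2H-pyran-6-yl)methyl]benzoyl}-3,6,8-trihydroxy-3-methyl-3,4-dihydronaphthalen-1(2H)-one (CNP0197349.1)
Conditions: H2 (1 atm), Pd/C, EtOAc–THF, rt, stopped as soon as the last benzyl ether is gone
Reagents that add atoms: none
Why: Hydrogenolysis of the five aryl and pyronyl benzyl ethers and of the tertiary benzyl ether under neutral conditions; the stereocentres are not touched, and the hydrogen-bonded aryl ketones and the 4-hydroxypyrone should be reduced much more slowly than the O-benzyl bonds are cleaved.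

**Compound list**

1 | 3,5-bis(benzyloxy)phenol | Oc1cc(OCc2ccccc2)cc(OCc2ccccc2)c1 | starting material
2 | 3,5-bis(benzyloxy)-2-bromophenol | Oc1cc(OCc2ccccc2)cc(OCc2ccccc2)c1Br | intermediate
3 | [3,5-bis(benzyloxy)-2-bromophenoxy]trimethylsilane | C[Si](C)(C)Oc1cc(OCc2ccccc2)cc(OCc2ccccc2)c1Br | intermediate
4 | lithium 3,5-bis(benzyloxy)-2-(trimethylsilyl)phenoxide | [Li]Oc1cc(OCc2ccccc2)cc(OCc2ccccc2)c1[Si](C)(C)C | intermediate
5 | 3,5-bis(benzyloxy)-2-(trimethylsilyl)phenyl trifluoromethanesulfonate | C[Si](C)(C)c1c(OS(=O)(=O)C(F)(F)F)cc(OCc2ccccc2)cc1OCc1ccccc1 | intermediate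
6 | methyl (3,5-dihydroxyphenyl)acetate | COC(=O)Cc1cc(O)cc(O)c1 | starting material
7 | methyl [3,5-bis(benzyloxy)phenyl]acetate | COC(=O)Cc1cc(OCc2ccccc2)cc(OCc2ccccc2)c1 | intermediate
8 | [3,5-bis(benzyloxy)phenyl]acetic acid | OC(=O)Cc1cc(OCc2ccccc2)cc(OCc2ccccc2)c1 | intermediate
9 | 2,2,6-trimethyl-4H-1,3-dioxin-4-one | CC1=CC(=O)OC(C)(C)O1 | starting material
10 | [3,5-bis(benzyloxy)phenyl]acetyl chloride | ClC(=O)Cc1cc(OCc2ccccc2)cc(OCc2ccccc2)c1 | intermediate
11 | lithium 2,2-dimethyl-6-methylidene-6H-1,3-dioxin-4-olate | C=C1C=C(O[Li])OC(C)(C)O1 | intermediate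
12 | 6-{3-[3,5-bis(benzyloxy)phenyl]-2-oxopropyl}-2,2-dimethyl-4H-1,3-dioxin-4-one | CC1(C)OC(=O)C=C(CC(=O)Cc2cc(OCc3ccccc3)cc(OCc3ccccc3)c2)O1 | intermediate
13 | 6-[3,5-bis(benzyloxy)phenyl]hex-1-ene-1,3,5-trione (acylketene) | O=C=CC(=O)CC(=O)Cc1cc(OCc2ccccc2)cc(OCc2ccccc2)c1 | intermediate
14 | 6-[3,5-bis(benzyloxy)benzyl]-4-hydroxy-2H-pyran-2-one | O=c1cc(O)cc(Cc2cc(OCc3ccccc3)cc(OCc3ccccc3)c2)o1 | intermediate
15 | 4-(benzyloxy)-6-[3,5-bis(benzyloxy)benzyl]-2H-pyran-2-one | O=c1cc(OCc2ccccc2)cc(Cc2cc(OCc3ccccc3)cc(OCc3ccccc3)c2)o1 | intermediate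
16 | N-{2,4-bis(benzyloxy)-6-[(4-(benzyloxy)-2-oxo-2H-pyran-6-yl)methyl]benzylidene}-N-methylmethanaminium chloride | C[N+](C)=Cc1c(OCc2ccccc2)cc(OCc2ccccc2)cc1Cc1cc(OCc2ccccc2)cc(=O)o1.[Cl-] | intermediate
17 | 2,4-bis(benzyloxy)-6-{[4-(benzyloxy)-2-oxo-2H-pyran-6-yl]methyl}benzaldehyde | O=Cc1c(OCc2ccccc2)cc(OCc2ccccc2)cc1Cc1cc(OCc2ccccc2)cc(=O)o1 | intermediate
18 | 2-(benzyloxy)propene (benzyl isopropenyl ether) | C=C(C)OCc1ccccc1 | starting material
19 | trichloroacetyl chloride | ClC(=O)C(Cl)(Cl)Cl | starting material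
20 | dichloroketene | ClC(Cl)=C=O | intermediate
21 | rac-3-(benzyloxy)-2,2-dichloro-3-methylcyclobutan-1-one | CC1(OCc2ccccc2)CC(=O)C1(Cl)Cl | intermediate
22 | 3-(benzyloxy)-3-methylcyclobutan-1-one (achiral) | CC1(OCc2ccccc2)CC(=O)C1 | intermediate
23 | lithium (3R)-3-(benzyloxy)-3-methylcyclobut-1-en-1-olate | C[C@@]1(OCc2ccccc2)CC(O[Li])=C1 | intermediate
24 | (3R)-3-(benzyloxy)-2-{[2,4-bis(benzyloxy)-6-{[4-(benzyloxy)-2-oxo-2H-pyran-6-yl]methyl}phenyl](hydroxy)methyl}-3-methylcyclobutan-1-one, epimers at C2 and the carbinol carbon | C[C@@]1(OCc2ccccc2)CC(=O)C1C(O)c1c(OCc2ccccc2)cc(OCc2ccccc2)cc1Cc1cc(OCc2ccccc2)cc(=O)o1 | intermediate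
25 | (2R,3R)-3-(benzyloxy)-2-[2,4-bis(benzyloxy)-6-{[4-(benzyloxy)-2-oxo-2H-pyran-6-yl]methyl}benzoyl]-3-methylcyclobutan-1-one | C[C@@]1(OCc2ccccc2)CC(=O)[C@@H]1C(=O)c1c(OCc2ccccc2)cc(OCc2ccccc2)cc1Cc1cc(OCc2ccccc2)cc(=O)o1 | intermediate
26 | 3,5-bis(benzyloxy)benzyne | C1(OCc2ccccc2)=CC(OCc2ccccc2)=CC#C1 | intermediate
27 | potassium benzocyclobutenoxide adduct of 25 and 26 (C4–C4a and C1–C8a formed, C1–C4 still intact, C3 as in 25) | C[C@@]1(OCc2ccccc2)CC3([O-])c4c(OCc5ccccc5)cc(OCc5ccccc5)cc4C13C(=O)c1c(OCc2ccccc2)cc(OCc2ccccc2)cc1Cc1cc(OCc2ccccc2)cc(=O)o1.[K+] | intermediate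
28 | (3R,4S)-3,6,8-tris(benzyloxy)-4-[2,4-bis(benzyloxy)-6-{[4-(benzyloxy)-2-oxo-2H-pyran-6-yl]methyl}benzoyl]-3-methyl-3,4-dihydronaphthalen-1(2H)-one | C[C@@]1(OCc2ccccc2)CC(=O)c2c(OCc3ccccc3)cc(OCc3ccccc3)cc2[C@@H]1C(=O)c1c(OCc2ccccc2)cc(OCc2ccccc2)cc1Cc1cc(OCc2ccccc2)cc(=O)o1 | intermediate
29 | (3R,4S)-4-{2,4-dihydroxy-6-[(4-hydroxy-2-oxo-2H-pyran-6-yl)methyl]benzoyl}-3,6,8-trihydroxy-3-methyl-3,4-dihydronaphthalen-1(2H)-one | C[C@@]1(O)CC(=O)c2c(O)cc(O)cc2[C@@H]1C(=O)c1c(O)cc(O)cc1Cc1cc(O)cc(=O)o1 | target

**Totals**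

Total step count: 14. Longest linear sequence: 10 steps (6 to 29 through steps 3–8 and 11–14).

**Steps most likely to fail**

Step 13. The diketonate may fail to arylate at its congested carbon. The aryl anion may be protonated, or may add to the aroyl carbonyl so that the acyl group migrates and the ring is not enlarged. The product enolate may expel benzyloxide from C3 and aromatise ring B to a naphthol. The aryne may also be consumed by the pyrone diene. The fallback sets out from 25 and makes the two ring B bonds one after the other. Pd-catalysed C-arylation of the 1,3-diketone with 1-bromo-3,5-bis(benzyloxy)benzene (Pd(OAc)2, P(t-Bu)3·HBF4, K3PO4, THF, 70 °C) would give (3R)-2-[3,5-bis(benzyloxy)phenyl]-2-aroyl-3-(benzyloxy)-3-methylcyclobutan-1-one F1. Hydroxide (LiOH, THF–H2O, 0 °C) should then open the strained, non-enolisable ring ketone by retro-Claisen cleavage to (3R)-3-(benzyloxy)-4-[3,5-bis(benzyloxy)phenyl]-3-methyl-5-oxo-5-aryl-pentanoic acid F2. Intramolecular Friedel–Crafts acylation ((CF3CO)2O, CH2Cl2, 0 °C) onto the ring A position ortho to the side chain, which is ortho and para to the two ether oxygens, closes ring B. C4 then equilibrates, and the sequence comes back to the route at 28.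

Step 11. The base may discriminate poorly between the two enantiotopic CH2 groups, because methyl and benzyloxy at C3 differ little in size. Proton exchange between enolate and unreacted ketone would erode the selectivity further. Addition to the hindered, electron-rich aldehyde may be slow enough for the enolate to deprotonate the ArCH2–pyrone methylene or to lose benzyloxide. The fallback sets out from 22 and gives up asymmetric deprotonation for resolution. LiN(i-Pr)2 in THF at −78 °C followed by 17 would give the racemic aldol adduct F3. Dess–Martin oxidation would give the racemic 2-aroylcyclobutanone F4. The conditions of step 13 would give the racemic hexa-O-benzyl tetralone F5. Preparative chromatography on a chiral stationary phase (amylose tris(3,5-dimethylphenylcarbamate), CO2–MeOH) then separates the enantiomers, and the (3R,4S)-enantiomer comes back to the route at 28.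

Step 12. The aldol adduct may undergo retro-aldol cleavage during oxidation. The neutral push–pull cyclobutane 25 may open heterolytically at C2–C3 (diketonate as leaving group, oxocarbenium at C3) on work-up or standing. The fallback sets out from 17 and never handles the neutral diketone. Chlorite oxidation (NaClO2, NaH2PO4, 2-methyl-2-butene, t-BuOH–H2O) would give 2,4-bis(benzyloxy)-6-{[4-(benzyloxy)-2-oxo-2H-pyran-6-yl]methyl}benzoic acid F6. Oxalyl chloride with catalytic DMF in CH2Cl2 would give the benzoyl chloride F7. Enolate 23, generated as in step 11 and transmetallated with MgBr2·OEt2, is C-acylated by F7 at −78 °C. The resulting metal enolate of 25 is carried in THF directly into step 13, so the fallback comes back to the route at 25 in its enolate form.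

**Further compounds**

F1 | step 13 | (3R)-2-[3,5-bis(benzyloxy)phenyl]-3-(benzyloxy)-2-[2,4-bis(benzyloxy)-6-{[4-(benzyloxy)-2-oxo-2H-pyran-6-yl]methyl}benzoyl]-3-methylcyclobutan-1-one | C[C@@]1(OCc2ccccc2)CC(=O)C1(c1cc(OCc2ccccc2)cc(OCc2ccccc2)c1)C(=O)c1c(OCc2ccccc2)cc(OCc2ccccc2)cc1Cc1cc(OCc2ccccc2)cc(=O)o1
F2 | step 13 | (3R)-3-(benzyloxy)-4-[3,5-bis(benzyloxy)phenyl]-5-[2,4-bis(benzyloxy)-6-{[4-(benzyloxy)-2-oxo-2H-pyran-6-yl]methyl}phenyl]-3-methyl-5-oxopentanoic acid | C[C@@](OCc1ccccc1)(CC(=O)O)C(c1cc(OCc2ccccc2)cc(OCc2ccccc2)c1)C(=O)c1c(OCc2ccccc2)cc(OCc2ccccc2)cc1Cc1cc(OCc2ccccc2)cc(=O)o1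
F3 | step 11 | racemic aldol adduct corresponding to 24 | CC1(OCc2ccccc2)CC(=O)C1C(O)c1c(OCc2ccccc2)cc(OCc2ccccc2)cc1Cc1cc(OCc2ccccc2)cc(=O)o1
F4 | step 11 | racemic 2-aroyl-3-(benzyloxy)-3-methylcyclobutan-1-one corresponding to 25 | CC1(OCc2ccccc2)CC(=O)C1C(=O)c1c(OCc2ccccc2)cc(OCc2ccccc2)cc1Cc1cc(OCc2ccccc2)cc(=O)o1
F5 | step 11 | racemic hexa-O-benzyl tetralone corresponding to 28 | CC1(OCc2ccccc2)CC(=O)c2c(OCc3ccccc3)cc(OCc3ccccc3)cc2C1C(=O)c1c(OCc2ccccc2)cc(OCc2ccccc2)cc1Cc1cc(OCc2ccccc2)cc(=O)o1
F6 | step 12 | 2,4-bis(benzyloxy)-6-{[4-(benzyloxy)-2-oxo-2H-pyran-6-yl]methyl}benzoic acid | OC(=O)c1c(OCc2ccccc2)cc(OCc2ccccc2)cc1Cc1cc(OCc2ccccc2)cc(=O)o1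
F7 | step 12 | 2,4-bis(benzyloxy)-6-{[4-(benzyloxy)-2-oxo-2H-pyran-6-yl]methyl}benzoyl chloride | ClC(=O)c1c(OCc2ccccc2)cc(OCc2ccccc2)cc1Cc1cc(OCc2ccccc2)cc(=O)o1
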